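## The problem

Target 19 has a single ring, an oxan-4-one. O1 joins C2, which carries the guaiacyl ring A, to C6, which carries the carbinol carbon C1'; the C2' methylene on C1' leads to the phenol ring B. The task is therefore to build a seven-carbon chain between two arenes and to close one C–O–C ring.

There are three stereocentres, C2 (S), C6 (R) and C1' (S). The ring substituents are cis (both equatorial) and the oxygens on C6 and C1' are anti. C1' is the α-carbon of a 3-arylpropanoic acid, so it can come from the chiral pool, and it biases addition at C6 in the Felkin–Anh sense, which is the anti sense needed. C6 cannot steer C2 kinetically across the ether oxygen of an open chain, so C2 needs a catalyst. Once the ring and the C4 ketone exist, however, C6 holds C2 thermodynamically, because the cis isomer is diequatorial and C2 can reopen by retro-oxa-Michael reaction or benzylic ionisation.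

The same reactivity marks what must be treated gently:
- the ketone is β-alkoxy on both flanks;
- the C2–O1 bond is benzylic and para to an oxygen donor, so it is prone to ionisation and hydrogenolysis;
- the carbonyl intermediates that carry C1' can epimerise;
- silicon can migrate between the vicinal oxygens on C6 and C1' under base.

The feature that makes the key step possible is that O1 places C2 and C6 at the spacing of a 4-oxa-1,7-diene. An open ether with a vinyl group on C2 and an allyl group on C6 closes to the six-membered ring by forming C3=C4, and that alkene, next to the allylic C2–O1 bond, is a latent C4 ketone.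

## Retrosynthesis

**Protecting groups (19 from 18 from 17).** No skeletal bond is cut. Both phenols are carried as benzyl ethers, which tolerate every organometallic step and leave together in one hydrogenolysis. The C1' oxygen is carried as a tert-butyldimethylsilyl ether, which does not chelate and is removed with buffered HF. Taking the silyl group off first (17 to 18) keeps the final hydrogenolysis (18 to 19) to the two fast aryl benzyl ethers, which gives the widest margin over cleavage of the ring benzylic C2–O1 bond.

**C4 carbonyl (17 from 16).** The C4=O bond is traced back to the C3=C4 alkene of dihydropyran 16. Hydroboration would put boron on C3, next to the inductively withdrawing C2–O1 bond, and epoxide opening would also favour C3. A Wacker-type oxidation has the opposite polarity: water attacks the alkene carbon farther from the allylic oxygen, which is C4. Precursor 16 has no β-alkoxy ketone, so nothing upstream can undergo retro-oxa-Michael reaction. The forward step must put oxygen on C4 and must not ionise the arylallyl ether, so a chloride-based PdCl2/CuCl/O2 system is chosen over variants run in strong acid.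

**Ring (16 from 15).** The C3=C4 bond is cut by ring-closing metathesis, giving the open diene ether 15. Cutting O1–C2 (oxa-Michael) or C2–C3 with O1–C6 (hetero-Diels–Alder) would each create a ring stereocentre in the ring-forming step. The metathesis cut creates none, so 15 already holds C2, C6 and C1'. Precursor 15 is acyclic and is the union of two fragments of similar size. The forward reaction has only to favour the six-membered ring over oligomers.

**Ether (15 from 13 and 5, through 14).** The O1–C2 bond is cut. The neighbouring O1–C6 cut would need an SN2 displacement at a hindered secondary carbon flanked by a silyl ether. The O1–C2 cut corresponds to a branched-selective iridium-catalysed allylic etherification of the linear cinnamyl carbonate 5 by alcohol 13, used as its zinc alkoxide 14. This sets C2 under ligand control and delivers the vinyl group needed for metathesis in the same step. A zinc alkoxide is preferred to a lithium or potassium alkoxide because it should not move the silyl group from the C1' oxygen to the C6 oxygen. The ketone stage offers a reserve if C2 is imperfectly set, since cis is the thermodynamic isomer.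

**C5–C6 bond (13 from 11, through 12).** The allyl group is cut from C6, giving α-silyloxy aldehyde 11. The anti relationship wanted is the Felkin–Anh outcome for a non-chelating α-silyloxy aldehyde, so a Brown allylation with the matched reagent enantiomer reinforces the substrate bias, the addition passing through borinate 12. The allyl group is also the second alkene for the metathesis.

**Chiral pool (11 from 10 from 9 from 8 from 6, through 7).** These are functional-group changes only. Commercial O-benzyl-L-tyrosine 6 already has ring B protected. Diazotisation replaces nitrogen by oxygen with retention through α-lactone 7, giving hydroxy acid 8. Esterification (9), silylation (10) and partial reduction give 11. Nothing in this sequence enolises C1' until the aldehyde, which is used at once at −78 °C.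

**Ring A partner (5 from 4 from 3 from 1 and 2).** The alkene of 5 is cut by a Horner–Wadsworth–Emmons disconnection to O-benzylvanillin 1 and phosphonate 2. Reduction of ester 3 gives alcohol 4, and acylation gives the tert-butyl carbonate 5. In the ring, the aryl-bearing alkene carbon of 5 becomes C2 and its neighbour becomes C3; the oxygenated CH2 leaves as ethene.

## Roads not taken

**Alternative 1:** The cut is on both sides of C4, with a 1,3-dithiane as the acyl dianion equivalent. Lithiated 2-(tert-butyldimethylsilyl)-1,3-dithiane A4 would open the tyrosine-derived epoxide A2 at C5. HMPA would then trigger a 1,4-Brook shift of silicon to the C6 oxygen, and the regenerated anion would open aryl oxirane A3 at C3, giving A1 in one flask.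
- Merits: two C–C bonds form in one operation. All three stereocentres come from enantiopure epoxides. The C4 carbonyl is placed without any regiochemical question, and on that point this road is better than the chosen one.
- Weak points: no ring is closed, and A1 is an open 1,5-dioxygenated chain. C2 and C6 already have the configuration they need in the ring, so neither oxygen can close by simple SN2 inversion. Closure would have to go through benzylic ionisation or elimination and oxa-Michael re-addition after the ketone is unmasked. The dithiane must be removed by oxidants or thiophilic metal salts in the presence of two electron-rich arenes. Epoxide A2 costs about as many steps as alcohol 13.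
- Comparison: after its key step this road still needs dithiane cleavage, selective desilylation, ring closure and deprotection. The chosen plan has the ring after its key step and three steps left. Against the certainty of A1 at C4, the chosen plan sets the inductive bias of the allylic ether and a hydration reserve.

**Alternative 2:** The cut is C2–C3 with O1–C6, a hetero-Diels–Alder reaction. Aldehyde A7 would add across the termini of siloxydiene A6 under a chiral tridentate Schiff-base CrCl complex (trivalent chromium), giving A5, in which C4 is already a silyl enol ether.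
- Merits: the ring, two bonds and both ring stereocentres are made at once, and the ketone appears on mild hydrolysis. A6 is two steps from aldehyde 11. This is the shortest road and it avoids the Wacker question altogether.
- Weak points: this catalyst class works best with reactive aldehydes and activated dienes. A7 is an electron-rich aromatic aldehyde, and A6 has no terminal alkoxy group and carries a bulky allylic stereocentre. Rate and the diene facial selectivity (catalyst against the C1' centre) are therefore both uncertain. The aryl acetate must later be cleaved by a nucleophile next to a β-alkoxy ketone.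
- Comparison: this road wins on step count and on C4. The chosen plan offers in return one stereocentre per step, each with an established induction model, and a ring closure of very high reliability.

**Alternative 3:** The cut is C5–C6 with O1–C6, a Maitland–Japp annulation. Under Yb(OTf)3, δ-hydroxy-β-ketoester A9 would condense with aldehyde 11 (Knoevenagel) and the C2 hydroxyl would add to the alkylidene, giving A8. One hydrogenolysis would then remove the benzyl ester with decarboxylation together with both phenol benzyl groups.
- Merits: it uses the same aldehyde 11, forms the ring and two bonds in one step, gives the cis ring by equilibration, and has a very short endgame. In step count it is at least as good as the chosen plan.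
- Weak points: A9 needs an enantioselective aldol reaction of an acetoacetate dienolate with the electron-rich aldehyde 1, and its benzylic hydroxyl dehydrates easily. The Lewis-acid Knoevenagel step exposes the epimerisable α-silyloxy aldehyde 11 at ambient temperature, which puts C1' at risk. A8 forms as keto/enol and ring-epimer mixtures.
- Comparison: the chosen plan consumes 11 at −78 °C under reagent control and sets C2 by a catalyst. It is longer by about two steps.

Key step: step 10

Assumption: with [Ir(cod)Cl]2, the (Sa,S,S) enantiomer of ligand L, (1,1'-binaphthalene-2,2'-diyl) N,N-bis(1-phenylethyl)phosphoramidite, is taken to deliver an oxygen nucleophile to the face of the arylallyl terminus that gives the (S)-ether; the centre is ligand-controlled, so the mirror-image ligand would be used if the sense were opposite.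

## Route

Step 1
Reactants: 1 4-(benzyloxy)-3-methoxybenzaldehyde; 2 triethyl phosphonoacetate
Product: 3 ethyl (2E)-3-[4-(benzyloxy)-3-methoxyphenyl]prop-2-enoate
Conditions: NaH, THF, 0 °C → rt
Reagents that add atoms: none
Why: Horner–Wadsworth–Emmons olefination of a non-enolisable aryl aldehyde with a stabilised phosphonate anion; reversible addition and syn-elimination should give the (E)-cinnamate.

Step 2
Reactants: 3 ethyl (2E)-3-[4-(benzyloxy)-3-methoxyphenyl]prop-2-enoate
Product: 4 (2E)-3-[4-(benzyloxy)-3-methoxyphenyl]prop-2-en-1-ol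
Conditions: i-Bu2AlH (2.5 equiv), CH2Cl2, −78 → 0 °C; aq. potassium sodium tartrate
Reagents that add atoms: none
Why: i-Bu2AlH reduces α,β-unsaturated esters by 1,2-addition to the allylic alcohol and leaves the aryl ethers alone.

Step 3
Reactants: 4 (2E)-3-[4-(benzyloxy)-3-methoxyphenyl]prop-2-en-1-ol
Product: 5 tert-butyl (2E)-3-[4-(benzyloxy)-3-methoxyphenyl]prop-2-en-1-yl carbonate
Conditions: Boc2O, n-Bu4NHSO4 (cat.), aq. NaOH, CH2Cl2, 0 °C → rt
Reagents that add atoms: di-tert-butyl dicarbonate (Boc2O), CC(C)(C)OC(=O)OC(=O)OC(C)(C)C
Why: Phase-transfer O-acylation of a primary allylic alcohol; the tert-butyl carbonate is chosen because the tert-butoxide it releases in step 9 is too hindered to compete as a nucleophile.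

Step 4
Reactants: 6 O-benzyl-L-tyrosine, (2S)-2-amino-3-[4-(benzyloxy)phenyl]propanoic acid
Product: 8 (2S)-3-[4-(benzyloxy)phenyl]-2-hydroxypropanoic acid, via alpha-lactone 7 (not isolated)
Conditions: NaNO2, 1 M H2SO4, H2O/1,4-dioxane, 0 °C → rt
Reagents that add atoms: water, O
Why: Diazotisation of an α-amino acid; the carboxylate displaces N2 with inversion to give α-lactone 7 and water opens it with a second inversion, so the (S) configuration that becomes C1' is retained.

Step 5
Reactants: 8 (2S)-3-[4-(benzyloxy)phenyl]-2-hydroxypropanoic acid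
Product: 9 methyl (2S)-3-[4-(benzyloxy)phenyl]-2-hydroxypropanoate
Conditions: MeOH, H2SO4 (cat.), 65 °C
Reagents that add atoms: methanol, CO
Why: Fischer esterification; the stereocentre is not enolised under acid catalysis in methanol and the aryl benzyl ether is stable.

Step 6
Reactants: 9 methyl (2S)-3-[4-(benzyloxy)phenyl]-2-hydroxypropanoate
Product: 10 methyl (2S)-3-[4-(benzyloxy)phenyl]-2-[(tert-butyldimethylsilyl)oxy]propanoate
Conditions: TBSCl, imidazole, DMF, rt
Reagents that add atoms: tert-butyldimethylsilyl chloride (TBSCl), CC(C)(C)[Si](C)(C)Cl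
Why: Standard silylation of a secondary alcohol; the bulky, non-chelating silyl ether prepares the Felkin–Anh bias of step 8 and survives steps 7 to 11.

Step 7
Reactants: 10 methyl (2S)-3-[4-(benzyloxy)phenyl]-2-[(tert-butyldimethylsilyl)oxy]propanoate
Product: 11 (2S)-3-[4-(benzyloxy)phenyl]-2-[(tert-butyldimethylsilyl)oxy]propanal
Conditions: i-Bu2AlH (1.1 equiv), CH2Cl2, −78 °C; MeOH, then aq. potassium sodium tartrate
Reagents that add atoms: none
Why: Partial reduction of an α-silyloxy ester, which at −78 °C stops at the aldehyde oxidation level; the aldehyde is used crude and cold so that C1' does not epimerise.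

Step 8
Reactants: 11 (2S)-3-[4-(benzyloxy)phenyl]-2-[(tert-butyldimethylsilyl)oxy]propanal
Product: 13 (2S,3R)-1-[4-(benzyloxy)phenyl]-2-[(tert-butyldimethylsilyl)oxy]hex-5-en-3-ol, via diisopinocampheylborinate 12 (not isolated)
Conditions: (+)-Ipc2BOMe [from (−)-α-pinene], CH2=CHCH2MgBr, Et2O, −78 °C → rt; then 11, −78 °C; then NaOH, H2O2, 0 °C → rt
Reagents that add atoms: allylmagnesium bromide, C=CC[Mg]Br
Why: Brown allylation through a chair six-membered transition state; the reagent from (−)-α-pinene delivers allyl to the Re face of the aldehyde and sets C6 as (R). The Felkin–Anh model for an α-silyloxy aldehyde prefers the same face, so reagent and substrate are matched for the 2,3-anti product; oxidative work-up cleaves borinate 12.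

Step 9
Reactants: 13 (2S,3R)-1-[4-(benzyloxy)phenyl]-2-[(tert-butyldimethylsilyl)oxy]hex-5-en-3-ol; 5 tert-butyl (2E)-3-[4-(benzyloxy)-3-methoxyphenyl]prop-2-en-1-yl carbonate
Product: 15 (1S)-1-[4-(benzyloxy)-3-methoxyphenyl]prop-2-en-1-yl (2S,3R)-1-[4-(benzyloxy)phenyl]-2-[(tert-butyldimethylsilyl)oxy]hex-5-en-3-yl ether, via zinc alkoxide 14 (not isolated)
Conditions: 13, Et2Zn (0.5 equiv), THF, 0 °C → rt; then 5 (1.3 equiv), [Ir(cod)Cl]2 (2.5 mol%), (Sa,S,S)-L (5 mol%), NH4I (20 mol%), THF, rt
Reagents that add atoms: none
Why: Iridium-catalysed branched-selective allylic etherification: the iridium phosphoramidite complex ionises 5 to an allyl complex that zinc alkoxide 14 attacks at the aryl-bearing terminus, with the face, and so the (S) configuration at C2, fixed by the ligand and not by the alcohol. The reaction type is established for zinc alkoxides of secondary alcohols, chiral ones included; the zinc alkoxide should neither attack the carbonate carbonyl nor move the silyl group between the vicinal oxygens.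

Step 10
Reactants: 15 (1S)-1-[4-(benzyloxy)-3-methoxyphenyl]prop-2-en-1-yl (2S,3R)-1-[4-(benzyloxy)phenyl]-2-[(tert-butyldimethylsilyl)oxy]hex-5-en-3-yl ether
Product: 16 (2S,6R)-2-[4-(benzyloxy)-3-methoxyphenyl]-6-[(1S)-2-[4-(benzyloxy)phenyl]-1-[(tert-butyldimethylsilyl)oxy]ethyl]-5,6-dihydro-2H-pyran
Conditions: second-generation Grubbs catalyst (5 mol%), CH2Cl2 (0.005 M), 40 °C
Reagents that add atoms: none
Why: Ring-closing olefin metathesis: the ruthenium benzylidene first exchanges with the unhindered terminal alkene of the allyl group on C6, placing the carbene on C4. Intramolecular [2+2] addition to the vinyl group on C2 gives a ruthenacyclobutane spanning C3 and C4, and cycloreversion releases the C3=C4 alkene of 16 and a ruthenium methylidene, which carries the chain while ethene escapes. The closest known reaction type is the metathesis of allyl homoallyl ethers (4-oxa-1,7-dienes) to dihydropyrans, including ethers made by iridium allylic etherification. The one ring closed is six-membered, formed by alkene–alkene metathesis of a 1,7-diene, and its alkene is necessarily cis. No stereocentre is formed or touched, since C2, C6 and C1' take part in no bond change, so the configuration of 15 passes unchanged into 16. The selectivity needed is ring closure over cross-metathesis oligomers and over alkene migration by ruthenium hydrides. It is secured by high dilution, the favourable ring size, the branching at C2 and C6 that brings the two alkenes together, the loss of ethene, and the absence of free hydroxyl or amine groups that could bind ruthenium.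

Step 11
Reactants: 16 (2S,6R)-2-[4-(benzyloxy)-3-methoxyphenyl]-6-[(1S)-2-[4-(benzyloxy)phenyl]-1-[(tert-butyldimethylsilyl)oxy]ethyl]-5,6-dihydro-2H-pyran
Product: 17 (2S,6R)-2-[4-(benzyloxy)-3-methoxyphenyl]-6-[(1S)-2-[4-(benzyloxy)phenyl]-1-[(tert-butyldimethylsilyl)oxy]ethyl]oxan-4-one
Conditions: PdCl2 (20 mol%), CuCl (1.5 equiv), O2 (1 atm), DMF/H2O (7:1), 45 °C
Reagents that add atoms: water, O
Why: Tsuji–Wacker oxidation of an internal allyl ether: hydroxypalladation puts oxygen on C4, the alkene carbon farther from the electron-withdrawing C2–O1 bond and the less hindered one, and β-hydride elimination with tautomerisation gives the β-alkoxy ketone, the regiochemistry typical of allyl ethers. No strong Brønsted acid is present, so the arylallyl ether and the silyl ether should survive; no stereocentre is involved.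

Step 12
Reactants: 17 (2S,6R)-2-[4-(benzyloxy)-3-methoxyphenyl]-6-[(1S)-2-[4-(benzyloxy)phenyl]-1-[(tert-butyldimethylsilyl)oxy]ethyl]oxan-4-one
Product: 18 (2S,6R)-2-[4-(benzyloxy)-3-methoxyphenyl]-6-[(1S)-2-[4-(benzyloxy)phenyl]-1-hydroxyethyl]oxan-4-one
Conditions: HF·pyridine, pyridine, THF, 0 °C → rt
Reagents that add atoms: none
Why: Fluoride cleavage of a secondary silyl ether under buffered, weakly acidic conditions; a basic fluoride source is avoided because it could open the β-alkoxy ketone by retro-oxa-Michael reaction.

Step 13
Reactants: 18 (2S,6R)-2-[4-(benzyloxy)-3-methoxyphenyl]-6-[(1S)-2-[4-(benzyloxy)phenyl]-1-hydroxyethyl]oxan-4-one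
Product: 19 (2S,6R)-2-(4-hydroxy-3-methoxyphenyl)-6-[(1S)-1-hydroxy-2-(4-hydroxyphenyl)ethyl]oxan-4-one
Conditions: H2 (1 atm), Pd/C (10%), EtOAc, rt
Reagents that add atoms: none
Why: Hydrogenolysis of aryl benzyl ethers over palladium on carbon is much faster in a neutral solvent than cleavage of the secondary, ring-bound benzylic C2–O1 bond, and the ketone is inert under these conditions.

## Compound list

1 | 4-(benzyloxy)-3-methoxybenzaldehyde | COc1cc(C=O)ccc1OCc1ccccc1 | starting material
2 | triethyl phosphonoacetate | CCOC(=O)CP(=O)(OCC)OCC | starting material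
3 | ethyl (2E)-3-[4-(benzyloxy)-3-methoxyphenyl]prop-2-enoate | CCOC(=O)/C=C/c1ccc(OCc2ccccc2)c(OC)c1 | intermediate
4 | (2E)-3-[4-(benzyloxy)-3-methoxyphenyl]prop-2-en-1-ol | OC/C=C/c1ccc(OCc2ccccc2)c(OC)c1 | intermediate
5 | tert-butyl (2E)-3-[4-(benzyloxy)-3-methoxyphenyl]prop-2-en-1-yl carbonate | CC(C)(C)OC(=O)OC/C=C/c1ccc(OCc2ccccc2)c(OC)c1 | intermediate
6 | O-benzyl-L-tyrosine, (2S)-2-amino-3-[4-(benzyloxy)phenyl]propanoic acid | N[C@@H](Cc1ccc(OCc2ccccc2)cc1)C(=O)O | starting material
7 | (3R)-3-{[4-(benzyloxy)phenyl]methyl}oxiran-2-one (α-lactone, not isolated) | O=C1O[C@@H]1Cc1ccc(OCc2ccccc2)cc1 | intermediate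
8 | (2S)-3-[4-(benzyloxy)phenyl]-2-hydroxypropanoic acid | O[C@@H](Cc1ccc(OCc2ccccc2)cc1)C(=O)O | intermediate
9 | methyl (2S)-3-[4-(benzyloxy)phenyl]-2-hydroxypropanoate | COC(=O)[C@@H](O)Cc1ccc(OCc2ccccc2)cc1 | intermediate
10 | methyl (2S)-3-[4-(benzyloxy)phenyl]-2-[(tert-butyldimethylsilyl)oxy]propanoate | COC(=O)[C@@H](O[Si](C)(C)C(C)(C)C)Cc1ccc(OCc2ccccc2)cc1 | intermediate
11 | (2S)-3-[4-(benzyloxy)phenyl]-2-[(tert-butyldimethylsilyl)oxy]propanal | O=C[C@@H](O[Si](C)(C)C(C)(C)C)Cc1ccc(OCc2ccccc2)cc1 | intermediate
12 | (2S,3R)-1-[4-(benzyloxy)phenyl]-2-[(tert-butyldimethylsilyl)oxy]hex-5-en-3-yl diisopinocampheylborinate, isopinocampheyl groups from (−)-α-pinene (not isolated) | O([C@@H]([C@@H](O[Si](C)(C)C(C)(C)C)Cc1ccc(OCc2ccccc2)cc1)CC=C)B([C@H]1C[C@H]2C[C@@H]([C@@H]1C)C2(C)C)[C@H]1C[C@H]2C[C@@H]([C@@H]1C)C2(C)C | intermediate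
13 | (2S,3R)-1-[4-(benzyloxy)phenyl]-2-[(tert-butyldimethylsilyl)oxy]hex-5-en-3-ol | O[C@@H]([C@@H](O[Si](C)(C)C(C)(C)C)Cc1ccc(OCc2ccccc2)cc1)CC=C | intermediate
14 | zinc bis{(2S,3R)-1-[4-(benzyloxy)phenyl]-2-[(tert-butyldimethylsilyl)oxy]hex-5-en-3-olate} (not isolated) | [Zn](O[C@@H]([C@@H](O[Si](C)(C)C(C)(C)C)Cc1ccc(OCc2ccccc2)cc1)CC=C)O[C@@H]([C@@H](O[Si](C)(C)C(C)(C)C)Cc1ccc(OCc2ccccc2)cc1)CC=C | intermediate
15 | (1S)-1-[4-(benzyloxy)-3-methoxyphenyl]prop-2-en-1-yl (2S,3R)-1-[4-(benzyloxy)phenyl]-2-[(tert-butyldimethylsilyl)oxy]hex-5-en-3-yl ether | COc1cc([C@H](C=C)O[C@@H]([C@@H](O[Si](C)(C)C(C)(C)C)Cc2ccc(OCc3ccccc3)cc2)CC=C)ccc1OCc1ccccc1 | intermediate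
16 | (2S,6R)-2-[4-(benzyloxy)-3-methoxyphenyl]-6-[(1S)-2-[4-(benzyloxy)phenyl]-1-[(tert-butyldimethylsilyl)oxy]ethyl]-5,6-dihydro-2H-pyran | COc1cc([C@@H]2C=CC[C@H]([C@@H](O[Si](C)(C)C(C)(C)C)Cc3ccc(OCc4ccccc4)cc3)O2)ccc1OCc1ccccc1 | intermediate
17 | (2S,6R)-2-[4-(benzyloxy)-3-methoxyphenyl]-6-[(1S)-2-[4-(benzyloxy)phenyl]-1-[(tert-butyldimethylsilyl)oxy]ethyl]oxan-4-one | COc1cc([C@@H]2CC(=O)C[C@H]([C@@H](O[Si](C)(C)C(C)(C)C)Cc3ccc(OCc4ccccc4)cc3)O2)ccc1OCc1ccccc1 | intermediate
18 | (2S,6R)-2-[4-(benzyloxy)-3-methoxyphenyl]-6-[(1S)-2-[4-(benzyloxy)phenyl]-1-hydroxyethyl]oxan-4-one | COc1cc([C@@H]2CC(=O)C[C@H]([C@@H](O)Cc3ccc(OCc4ccccc4)cc3)O2)ccc1OCc1ccccc1 | intermediate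
19 | (2S,6R)-2-(4-hydroxy-3-methoxyphenyl)-6-[(1S)-1-hydroxy-2-(4-hydroxyphenyl)ethyl]oxan-4-one | COc1cc([C@@H]2CC(=O)C[C@H]([C@@H](O)Cc3ccc(O)cc3)O2)ccc1O | target

## Step count and least certain steps

Total step count: 13 (three to carbonate 5, five to alcohol 13, five after their union). Longest linear sequence: 10 steps (6 to 19, steps 4 to 13).

**Step 10 (key step).** The most likely failure is that ring closure at the doubly branched arylallyl ether terminus is slow. Intermolecular metathesis through the exposed allyl terminus, or migration of the allyl double bond by ruthenium hydrides followed by ring contraction, could then compete. The fallback closes the ring at O1–C2 by oxa-Michael addition instead. It sets out from aldehydes 1 and 11 and returns at ketone 17. Claisen–Schmidt condensation of 1 with acetone (aq. NaOH) should give (3E)-4-[4-(benzyloxy)-3-methoxyphenyl]but-3-en-2-one F1. Me3SiOTf and Et3N would convert it into {[(3E)-4-[4-(benzyloxy)-3-methoxyphenyl]buta-1,3-dien-2-yl]oxy}trimethylsilane F2. A Mukaiyama aldol addition of F2 to 11 (BF3·OEt2, CH2Cl2, −78 °C), Felkin-selective for α-silyloxy aldehydes, should give (1E,5R,6S)-1-[4-(benzyloxy)-3-methoxyphenyl]-7-[4-(benzyloxy)phenyl]-6-[(tert-butyldimethylsilyl)oxy]-5-hydroxyhept-1-en-3-one F3. Catalytic camphorsulfonic acid in CH2Cl2 would then cyclise F3 by 6-endo oxa-Michael addition to the thermodynamically favoured cis ketone 17.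

**Step 9.** The most likely failure is loss of stereochemical control at C2, through incomplete facial control in a mismatched catalyst–alcohol pairing or reversible ionisation of the electron-rich arylallyl system. Slow attack of the hindered alkoxide with more linear ether, and base-induced silyl migration between the vicinal oxygens, are further possibilities. The fallback moves control of C2 from kinetics to thermodynamics. It sets out from the crude etherification product and returns at ketone 17. Diene 15 is carried on together with its C2 epimer, (1R)-1-[4-(benzyloxy)-3-methoxyphenyl]prop-2-en-1-yl (2S,3R)-1-[4-(benzyloxy)phenyl]-2-[(tert-butyldimethylsilyl)oxy]hex-5-en-3-yl ether F4. Metathesis as in step 10 would give, beside 16, the trans ring (2R,6R)-2-[4-(benzyloxy)-3-methoxyphenyl]-6-[(1S)-2-[4-(benzyloxy)phenyl]-1-[(tert-butyldimethylsilyl)oxy]ethyl]-5,6-dihydro-2H-pyran F5. Oxidation as in step 11 would give, beside 17, (2R,6R)-2-[4-(benzyloxy)-3-methoxyphenyl]-6-[(1S)-2-[4-(benzyloxy)phenyl]-1-[(tert-butyldimethylsilyl)oxy]ethyl]oxan-4-one F6. Brief treatment of the ketone mixture with catalytic camphorsulfonic acid in CH2Cl2 should reopen the benzylic C2–O1 bond (retro-oxa-Michael or benzylic ionisation) and reclose it to the diequatorial cis isomer 17, with C6 acting as the anchor.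

**Step 11.** The most likely failures are attack of water at C3 instead of C4 and slow turnover of the internal alkene, which would give palladium time to open the allylic ether. The fallback is a two-step hydration and oxidation with the same polarity. It sets out from 16 and returns at 17. Oxymercuration–demercuration (Hg(OAc)2, THF/H2O; then NaBH4, aq. NaOH), which also places oxygen distal to an allylic ether, should give (2S,6R)-2-[4-(benzyloxy)-3-methoxyphenyl]-6-[(1S)-2-[4-(benzyloxy)phenyl]-1-[(tert-butyldimethylsilyl)oxy]ethyl]oxan-4-ol F7. Its C4 configuration does not matter, because Dess–Martin periodinane (NaHCO3, CH2Cl2) converts either epimer into 17.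

**Step 13.** The most likely failure is over-reduction: once ring A is a free, electron-rich phenol, the ring benzylic C2–O1 bond may itself be hydrogenolysed. The fallback replaces reductive cleavage by Lewis-acid debenzylation. It sets out from 18 and returns at 19 without any new compound (entry F0). BCl3 with pentamethylbenzene as benzyl-cation scavenger in CH2Cl2 at −78 °C cleaves aryl benzyl ethers, and the aryloxyboron species formed make ring A less able to support ionisation at C2 until aqueous work-up.

Further compounds

F1 | step 10 | (3E)-4-[4-(benzyloxy)-3-methoxyphenyl]but-3-en-2-one | COc1cc(/C=C/C(C)=O)ccc1OCc1ccccc1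
F2 | step 10 | {[(3E)-4-[4-(benzyloxy)-3-methoxyphenyl]buta-1,3-dien-2-yl]oxy}trimethylsilane | COc1cc(/C=C/C(=C)O[Si](C)(C)C)ccc1OCc1ccccc1
F3 | step 10 | (1E,5R,6S)-1-[4-(benzyloxy)-3-methoxyphenyl]-7-[4-(benzyloxy)phenyl]-6-[(tert-butyldimethylsilyl)oxy]-5-hydroxyhept-1-en-3-one | COc1cc(/C=C/C(=O)C[C@@H](O)[C@@H](O[Si](C)(C)C(C)(C)C)Cc2ccc(OCc3ccccc3)cc2)ccc1OCc1ccccc1
F4 | step 9 | (1R)-1-[4-(benzyloxy)-3-methoxyphenyl]prop-2-en-1-yl (2S,3R)-1-[4-(benzyloxy)phenyl]-2-[(tert-butyldimethylsilyl)oxy]hex-5-en-3-yl ether | COc1cc([C@@H](C=C)O[C@@H]([C@@H](O[Si](C)(C)C(C)(C)C)Cc2ccc(OCc3ccccc3)cc2)CC=C)ccc1OCc1ccccc1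
F5 | step 9 | (2R,6R)-2-[4-(benzyloxy)-3-methoxyphenyl]-6-[(1S)-2-[4-(benzyloxy)phenyl]-1-[(tert-butyldimethylsilyl)oxy]ethyl]-5,6-dihydro-2H-pyran | COc1cc([C@H]2C=CC[C@H]([C@@H](O[Si](C)(C)C(C)(C)C)Cc3ccc(OCc4ccccc4)cc3)O2)ccc1OCc1ccccc1
F6 | step 9 | (2R,6R)-2-[4-(benzyloxy)-3-methoxyphenyl]-6-[(1S)-2-[4-(benzyloxy)phenyl]-1-[(tert-butyldimethylsilyl)oxy]ethyl]oxan-4-one | COc1cc([C@H]2CC(=O)C[C@H]([C@@H](O[Si](C)(C)C(C)(C)C)Cc3ccc(OCc4ccccc4)cc3)O2)ccc1OCc1ccccc1
F7 | step 11 | (2S,6R)-2-[4-(benzyloxy)-3-methoxyphenyl]-6-[(1S)-2-[4-(benzyloxy)phenyl]-1-[(tert-butyldimethylsilyl)oxy]ethyl]oxan-4-ol (C4 epimers) | COc1cc([C@@H]2CC(O)C[C@H]([C@@H](O[Si](C)(C)C(C)(C)C)Cc3ccc(OCc4ccccc4)cc3)O2)ccc1OCc1ccccc1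
F0 | step 13 | none | none
A1 | alternative 1 | (1S)-1-[4-(benzyloxy)-3-methoxyphenyl]-2-{2-[(2R,3S)-4-[4-(benzyloxy)phenyl]-2,3-bis[(tert-butyldimethylsilyl)oxy]butyl]-1,3-dithian-2-yl}ethan-1-ol | COc1cc([C@@H](O)CC2(C[C@H]([C@@H](O[Si](C)(C)C(C)(C)C)Cc3ccc(OCc4ccccc4)cc3)O[Si](C)(C)C(C)(C)C)SCCCS2)ccc1OCc1ccccc1
A2 | alternative 1 | (2R)-2-[(1S)-2-[4-(benzyloxy)phenyl]-1-[(tert-butyldimethylsilyl)oxy]ethyl]oxirane | C1O[C@H]1[C@@H](O[Si](C)(C)C(C)(C)C)Cc1ccc(OCc2ccccc2)cc1
A3 | alternative 1 | (2R)-2-[4-(benzyloxy)-3-methoxyphenyl]oxirane | COc1cc([C@@H]2CO2)ccc1OCc1ccccc1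
A4 | alternative 1 | 2-(tert-butyldimethylsilyl)-1,3-dithiane | CC(C)(C)[Si](C)(C)C1SCCCS1
A5 | alternative 2 | 4-[(2S,6R)-6-[(1S)-2-[4-(benzyloxy)phenyl]-1-[(tert-butyldimethylsilyl)oxy]ethyl]-4-[(triethylsilyl)oxy]-3,6-dihydro-2H-pyran-2-yl]-2-methoxyphenyl acetate | COc1cc([C@@H]2CC(O[Si](CC)(CC)CC)=C[C@H]([C@@H](O[Si](C)(C)C(C)(C)C)Cc3ccc(OCc4ccccc4)cc3)O2)ccc1OC(C)=O
A6 | alternative 2 | triethyl{[(3E,5S)-6-[4-(benzyloxy)phenyl]-5-[(tert-butyldimethylsilyl)oxy]hexa-1,3-dien-2-yl]oxy}silane | C=C(O[Si](CC)(CC)CC)/C=C/[C@@H](O[Si](C)(C)C(C)(C)C)Cc1ccc(OCc2ccccc2)cc1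
A7 | alternative 2 | 4-formyl-2-methoxyphenyl acetate | COc1cc(C=O)ccc1OC(C)=O
A8 | alternative 3 | benzyl (2R,6S)-6-[4-(benzyloxy)-3-methoxyphenyl]-2-[(1S)-2-[4-(benzyloxy)phenyl]-1-[(tert-butyldimethylsilyl)oxy]ethyl]-4-hydroxy-5,6-dihydro-2H-pyran-3-carboxylate | COc1cc([C@@H]2CC(O)=C(C(=O)OCc4ccccc4)[C@H]([C@@H](O[Si](C)(C)C(C)(C)C)Cc3ccc(OCc5ccccc5)cc3)O2)ccc1OCc1ccccc1
A9 | alternative 3 | benzyl (5S)-5-[4-(benzyloxy)-3-methoxyphenyl]-5-hydroxy-3-oxopentanoate | COc1cc([C@@H](O)CC(=O)CC(=O)OCc2ccccc2)ccc1OCc1ccccc1
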